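One thing should hold still from flask to flask: how the partner divides once it is the limiting reagent. The other thing to settle is what happens to the target afterwards.

| setting | maple | larch | oak | autumn | winter | spring | midnight |
|---|---|---|---|---|---|---|---|
| starting material | 20 mM | 20 mM | 10 mM | 20 mM | 20 mM | 20 mM | 20 mM |
| partner | 11 mM | 44 mM | 22 mM | 22.0 mM | 22.0 mM | 22.0 mM | 22.0 mM |
| second substrate | 20 mM | 20 mM | 20 mM | 20.0 mM | 20.0 mM | 20.0 mM | 20.0 mM |
| third substrate | 20 mM | 20 mM | 20 mM | 20.0 mM | 20.0 mM | 20.0 mM | 20.0 mM |
| temperature | −28 °C | −11 °C | −28 °C | −35 °C | −5 °C |  | −20 °C |
| remark | run made earlier | run made earlier | run made earlier |  |  | at −35 °C until 50 s, from then on at −5 °C |  |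
| time |  |  |  | 2.5 min | 2.5 min | 2.5 min | 2.5 min |

| run | time / s | target / % |
|---|---|---|
| maple | 12.0 | 16.6 |
| maple | 25.0 | 21.1 |
| maple | 40.0 | 22.6 |
| maple | 50.0 | 22.3 |
| maple | 60.0 | 22.7 |
| maple | 80.0 | 22.5 |
| maple | 90.0 | 21.7 |
| larch | 10.0 | 75.1 |
| larch | 12.0 | 77.1 |
| larch | 15.0 | 78.4 |
| larch | 20.0 | 79.7 |
| larch | 25.0 | 80.4 |
| larch | 30.0 | 81.2 |
| oak | 20.0 | 41.9 |
| oak | 40.0 | 52.1 |
| oak | 50.0 | 54.7 |
| oak | 80.0 | 57.5 |
| oak | 90.0 | 58.3 |

(standard deviation of a reading: 0.3 percentage points)

- the numbers in the tables scatter with a standard deviation of 0.3 percentage points

1. which flask leads in amount of target, in percent of the starting material charged ("all alike" within 1.5 percentage points) (autumn / winter / spring / midnight / all alike)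
2. how much target is there at the end, in percent of the starting material charged: autumn
3. how much target is there at the end, in percent of the starting material charged: winter
4. how much target is there at the end, in percent of the starting material charged: spring
5. how much target is there at the end, in percent of the starting material charged: midnight

Call s the split, the part of the partner that ends as target. Maple's flat stretch gives 41.0%, as a reading. As odds against the rest that is 0.694, and I let the odds follow the ratio c(starting material)/c(third substrate). Oak, with half that ratio, should then give a split of 25.8%, and its last reading, still climbing, gives 26.5%. So the rule passes a test on a run that did not make it. I also freeze s across temperature, although maple and oak both stand at −28 °C. A flask with 22.0 mM of partner should then make M = s·c(partner)/c(starting material) = 45.1% of target.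

Here two chemists part. The first says that what is made stays, so the four flasks end close to M. Maple's drop from its flat stretch to the last reading is 0.83 points, and with a scatter of 0.3 points that is thin evidence.

The second, whom I side with, takes the drop as real and reads from it a fall of target of 0.0565 min⁻¹ at maple's temperature. First readings of larch and oak suggest that target forms 2.56 times as fast at larch's temperature. Borrowing that factor for the fall over 2.5 min, as an estimate, leaves winter about 31.4%, and lower is likely, since winter stands warmer than larch. Autumn stands colder than maple, so it should end between 39.2% and M. My order is autumn, midnight, spring, winter.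

The forecast sides with the first chemist, “each run stops when the partner runs out”, and gives autumn the lead with 47%, midnight 45%, spring 44% and winter 38.5%.

The flasks give autumn 45.1%, midnight 35.1%, spring 22.8% and winter 17.2%, so target does fall, and in winter further than my 31.4%. Side product holds two units of starting material, one of them former target, so winter's target made is 47.5%, beside M of 45.1%. The first chemist keeps the cold end: autumn holds 5.96% side product.

    2 partner → self-condensation product (k = 0.210 M⁻¹ s⁻¹, Ea = 50.0 kJ mol⁻¹)
    third substrate + partner → third product (k = 5.20 M⁻¹ s⁻¹, Ea = 48.0 kJ mol⁻¹)
    second substrate + partner → second product (k = 0.520 M⁻¹ s⁻¹, Ea = 54.0 kJ mol⁻¹)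
    starting material + target → side product (k = 0.240 M⁻¹ s⁻¹, Ea = 55.0 kJ mol⁻¹)
    starting material + partner → target (k = 4.70 M⁻¹ s⁻¹, Ea = 48.0 kJ mol⁻¹)
    (constants at −20 °C)

The neighbour of winter with 34 mM of starting material should by the rule have odds 1.18, hence a split of 54.1% and 11.9 mM of target made. That flask shows 12.4 mM made, with 4.40% target standing at the end.

The runs were computed for an exercise, and the scatter is random.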